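Assumption: (S)-4-hydroxymandelic acid is taken as a catalogue compound of high enantiomeric purity. The oxolane is numbered O1, C2 (aryl), C3 (one-carbon branch), C4 (carbinol branch), C5 (methylene) throughout, also in the compound names.

## Analysis of the target

The target 22 is a 2,3,4-trisubstituted oxolane in which C5 is an unsubstituted methylene. C2 carries a 4-hydroxyphenyl group, C3 an acetoxymethyl group and C4 an exocyclic acetoxy(4-methoxyphenyl)methyl group. The three ring stereocentres are contiguous and all-trans (2R,3S,4R). The fourth, the (S)-carbinol carbon, lies outside the ring next to C4, where the ring can bias it but not fix it. Three groups are sensitive: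

- the free phenol, which is para to the benzylic ether carbon C2 and can open the ring through a quinone methide under base or oxidants;
- the 4-methoxybenzylic acetate, which ionises under acid;
- the two alkyl acetates, which must coexist with a free phenol at the end.

The synthesis is hard because three contiguous ring centres, one exocyclic centre and a phenol/alcohol differentiation must all be handled. The strategy rests on reading C5, C4 and the carbinol carbon as an aryl vinyl ketone (C4 the α-carbon, C5 the β-methylene on O1), and C3 with its branch as the β-carbon of a nitroalkene whose nitromethyl group is a masked hydroxymethyl group. C2 with its oxygen and aryl group corresponds to the carbinol carbon of 4-hydroxymandelic acid.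

## Retrosynthetic reasoning

**22 to 21.** The O–Si bond on the phenol is cut last. The phenol has to stay masked until both acetates are present, because a free phenol would be acetylated first. An aryl silyl ether falls to buffered fluoride without loss of esters.

**21 to 20.** Both acetyl C–O bonds are cut together, giving diol 20. One acetylation can serve both positions only if the two hydroxyl groups appear late and unprotected, and this fixes the order of the reductions before it.

**20 to 19.** The carbinol C–H bond is cut, giving aryl ketone 19. The exocyclic centre is the one the ring cannot set reliably, so it is assigned to a catalyst-controlled reduction. The same ketone makes C4 epimerisable and drives the ring construction.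

**19 to 18 to 16.** The hydroxymethyl group is traced through aldehyde 18 to the nitromethyl group of 16; the species actually oxidised is sodium nitronate 17, made in the flask from 16. The aldehyde is reduced before the ketone: while the ketone is present, C3 and C4 are each flanked by a carbonyl group and trans is the stable arrangement. A free carbinol next to the aldehyde would instead trap any C3 epimer as a lactol. The forward steps must convert a primary nitro group to an aldehyde without over-oxidation and reduce that aldehyde beside an aryl ketone.

**16 to 10 and 13.** Two bonds are cut, O1–C5 and C3–C4, each as a retro-Michael step. The cuts give two stable fragments of similar size. Hydroxy nitroalkene 10 carries C2, C3 and the branch carbon; vinyl ketone 13 carries C5, C4, the carbinol carbon and the anisyl ring. Cutting at C2–C3 or C4–C5 would give no such polarity match. This disconnection is convergent and builds the ring, two skeletal bonds and two stereocentres in one operation. In the forward direction the alkoxide of 10 must add to the terminal carbon of 13, the enolate must close on the nitroalkene under control of C2, and C4 must settle trans.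

**10 to 9 to 7 to 5 and 6.** The nitroalkene double bond is cut through silyl ether 9 and nitro alcohol 7, which separates aldehyde 5 from nitromethane 6. The nitroaldol/dehydration pair is the standard entry to γ-oxygenated nitroalkenes; the carbinol must be protected while it is carried out.

**5 to 4 to 2 to 1.** Aldehyde 5 is the partially reduced form of ester 4, which comes from methyl ester 2 and acid 1. The C2 stereocentre is bought. Two different silyl groups are used so that the carbinol can be unmasked in acid while the phenol stays protected to the end.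

**13 to 11.** The terminal methylene carbon (C5) is cut from the acetyl group of 11; the forward reaction is an α-methylenation.

## Alternatives that were turned down

**Alternative 1:** butenolide conjugate addition with enolate trapping.
- Disconnection: the bond from C4 to the future carbinol carbon and the bond from C3 to its hydroxymethyl carbon, both made on the preformed five-membered ring of the chiral butenolide A2.
- Forward key step: the lithio derivative of dithiane A3 adds to the β-carbon of A2 anti to the menthyloxy group. The lactone enolate is then hydroxymethylated by formaldehyde A4 anti to the new substituent, giving lactone A1.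
- For: conjugate addition with enolate trapping on this butenolide is well established, and the auxiliary fixes C3 and C4 in absolute terms. In precedent and predictability at these two centres it is stronger than the chosen route.
- Against: no ring is closed and two ring atoms are at the wrong oxidation level. The lactone carbonyl carbon has to become C2 by aryl addition and lactol reduction, so the C2 centre is made late under substrate control. The acetal carbon has to be reduced to the C5 methylene. Both changes pass through oxocarbenium ions beside a dithiane and a free hydroxymethyl group, which can also be lost by retro-aldol cleavage. The carbinol centre is still open after the dithiane is unmasked, so the same ketone reduction is needed.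
- Comparison: the sequence after A1 is clearly longer than the five steps that follow 16. The chosen route delivers the ring, the aryl-bearing C2 centre and both ring-forming bonds in one step, at the price of an untested pairing.

**Alternative 2:** anodic quinone methide closure.
- Disconnection: the O1–C2 bond of the finished skeleton.
- Forward key step: anodic oxidation of the 4-alkylphenol A6 gives quinone methide A7. The C5 hydroxyl group adds to the methide carbon in a 5-exo closure and restores the phenol, giving A5.
- For: the phenol needs no protecting group and the oxidation needs no reagent. The other primary hydroxyl group could only close a four-membered ring. Reversible addition to a quinone methide should favour the 2,3-trans aryl group. In protecting-group economy at the phenol, and probably in trans selectivity at C2, it is as strong as or stronger than the chosen route.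
- Against: A5 is itself a 4-alkylphenol whose benzylic carbon now bears oxygen, so it is oxidised at least as easily as A6. Renewed quinone methide formation at C2, ring opening, solvent capture and phenoxyl coupling all compete, and the anisyl ring is a second oxidisable arene. The step makes one C–O bond and one stereocentre. Every C–C bond and the C3, C4 and carbinol centres must first be set in an open chain. After A5 the primary alcohol cannot be acetylated beside a free phenol without a detour.
- Comparison: the chosen route assembles skeleton and ring together from two small fragments and keeps the phenol inert until the last step.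

**Alternative 3:** Prins cyclisation with acetate capture.
- Disconnection: O1–C5 and C5–C4 with C5 supplied by A4, together with the carbinol C–O bond.
- Forward key step: homoallylic alcohol A9 condenses with A4 under a strong Lewis acid to an oxocarbenium ion. The styrenyl double bond attacks through C4 because the distal carbon becomes an anisyl-stabilised cation, and acetate from the medium captures that cation, giving triacetate A8.
- For: it is by far the shortest plan. The ring, two bonds, the carbinol C–O bond and an acetate arrive together, and A8 is one selective phenol deacetylation from 22. In step economy it is stronger than the chosen route.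
- Against: the carbinol centre arises by capture of a planar, long-lived 4-methoxybenzylic cation outside the ring, and the acetate formed re-ionises under the same acid. Its configuration would rest on a weak equilibrium preference. A9 is a benzylic homoallylic alcohol, so its oxocarbenium ion can undergo 2-oxonia-Cope rearrangement, which scrambles C2 and C3. The benzylic hydroxyl group may ionise, and elimination to a styrene competes with capture.
- Comparison: the chosen route is longer, but it sets the carbinol with a chiral catalyst on a ketone and carries C2 from the chiral pool without passing through cations.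

Key step: step 8

## Route

Step 1
Reactants: 1 (S)-4-hydroxymandelic acid
Product: 2 methyl (S)-2-hydroxy-2-(4-hydroxyphenyl)acetate
Conditions: MeI (1.2 equiv), KHCO3 (1.5 equiv), DMF, rt
Reagents that add atoms: iodomethane, CI
Why: Carboxylate alkylation (SN2); KHCO3 deprotonates only the carboxylic acid, so the phenol and the benzylic alcohol are not methylated, and no acid is present that could ionise the 4-hydroxybenzylic carbinol and erode the stereocentre.

Step 2
Reactants: 2 methyl (S)-2-hydroxy-2-(4-hydroxyphenyl)acetate
Product: 4 methyl (S)-2-(triethylsilyloxy)-2-[4-(triisopropylsilyloxy)phenyl]acetate, via phenol triisopropylsilyl ether 3 (not isolated)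
Conditions: i-Pr3SiCl (1.05 equiv), imidazole (3 equiv), DMF, 0 °C → rt; then Et3SiCl (1.3 equiv), rt
Reagents that add atoms: triisopropylsilyl chloride, CC(C)[Si](Cl)(C(C)C)C(C)C; triethylsilyl chloride, CC[Si](Cl)(CC)CC
Why: Imidazole-promoted silyl ether formation; the phenol reacts with the bulky chlorosilane far faster than the hindered α-hydroxy ester, which then takes the small triethylsilyl group. The two ethers differ by orders of magnitude in acid lability, which step 6 uses.

Step 3
Reactants: 4 methyl (S)-2-(triethylsilyloxy)-2-[4-(triisopropylsilyloxy)phenyl]acetate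
Product: 5 (S)-2-(triethylsilyloxy)-2-[4-(triisopropylsilyloxy)phenyl]acetaldehyde
Conditions: i-Bu2AlH (1.15 equiv), CH2Cl2, −78 °C; MeOH, then aq. potassium sodium tartrate
Reagents that add atoms: none
Why: Partial reduction of an ester; the α-silyloxy group stabilises the tetrahedral aluminium hemiacetal at −78 °C, so the aldehyde is released only on work-up. Aldehyde 5 is used at once because its benzylic α-hydrogen is enolisable.

Step 4
Reactants: 5 (S)-2-(triethylsilyloxy)-2-[4-(triisopropylsilyloxy)phenyl]acetaldehyde; 6 nitromethane
Product: 7 (2RS,3S)-1-nitro-3-(triethylsilyloxy)-3-[4-(triisopropylsilyloxy)phenyl]propan-2-ol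
Conditions: 6 (10 equiv), i-Pr2NEt (0.1 equiv), THF, 0 °C
Reagents that add atoms: none
Why: Henry (nitroaldol) reaction; the large excess of 6 holds the amine as its nitronate salt, which should add to the reactive α-oxygenated aldehyde faster than the aldehyde enolises. The new carbinol centre is of no consequence because step 5 removes it.

Step 5
Reactants: 7 (2RS,3S)-1-nitro-3-(triethylsilyloxy)-3-[4-(triisopropylsilyloxy)phenyl]propan-2-ol
Product: 9 (R,E)-triethyl({3-nitro-1-[4-(triisopropylsilyloxy)phenyl]prop-2-en-1-yl}oxy)silane, via nitro mesylate 8 (not isolated)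
Conditions: MsCl (1.2 equiv), i-Pr2NEt (2.5 equiv), CH2Cl2, −78 → −20 °C
Reagents that add atoms: none
Why: Mesylation followed by E1cB elimination of the β-nitro mesylate gives the conjugated nitroalkene, with the E isomer strongly favoured. The hindered amine and the low temperature limit deprotonation at the benzylic γ-position. The descriptor changes from S to R only because the priorities change.

Step 6
Reactants: 9 (R,E)-triethyl({3-nitro-1-[4-(triisopropylsilyloxy)phenyl]prop-2-en-1-yl}oxy)silane
Product: 10 (R,E)-3-nitro-1-[4-(triisopropylsilyloxy)phenyl]prop-2-en-1-ol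
Conditions: AcOH/THF/H2O (3:1:1), rt
Reagents that add atoms: none
Why: Acid-catalysed solvolysis of a silyl ether; aqueous acetic acid cleaves the triethylsilyl alkyl ether while the aryl triisopropylsilyl ether is inert. The nitrovinyl group disfavours ionisation of the benzylic C–O bond, so the carbinol should keep its configuration.

Step 7
Reactants: 11 1-(4-methoxyphenyl)ethanone
Product: 13 1-(4-methoxyphenyl)prop-2-en-1-one, via Mannich base 12 (not isolated)
Conditions: (CH2O)n (3 equiv), i-Pr2NH·CF3CO2H (1 equiv), CF3CO2H (0.1 equiv), THF, reflux
Reagents that add atoms: paraformaldehyde (as formaldehyde), C=O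
Why: Mannich condensation followed by β-elimination of the amine (α-methylenation); the iminium ion is trapped by the enol of 11, and the hindered Mannich base 12 loses diisopropylamine on heating. Ketone 13 polymerises readily and is used the same day.

Step 8
Reactants: 10 (R,E)-3-nitro-1-[4-(triisopropylsilyloxy)phenyl]prop-2-en-1-ol; 13 1-(4-methoxyphenyl)prop-2-en-1-one
Product: 16 (2R,3S,4R)-4-(4-methoxybenzoyl)-3-(nitromethyl)-2-[4-(triisopropylsilyloxy)phenyl]oxolane, via potassium enolate 14 (not isolated), via potassium nitronate 15 (not isolated)
Conditions: 13 (1.3 equiv), THF (high dilution), −78 °C; KN(SiMe3)2 (1.05 equiv), slow addition; AcOH (1.5 equiv), −78 °C; silica plug; then DBU (0.1 equiv), CH2Cl2, 0 °C → rt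
Reagents that add atoms: none
Why: Proposed new method: KN(SiMe3)2 removes the hydroxyl proton of 10 faster than any carbon-bound proton, the potassium alkoxide adds to the unsubstituted terminus of 13 (O1–C5) to give enolate 14, which an alcohol cannot quench and which closes on the tethered nitroalkene (C4–C3) to give nitronate 15, and acetic acid then protonates 15 at carbon. The closest known reactions are the oxa-Michael–Michael dominos of 2-(2-nitrovinyl)phenols with enones, which give chromans, and the annulations of γ-hydroxy enones with nitroalkenes, which give oxolanes with the opposite polarity pattern; an aliphatic γ-hydroxy nitroalkene serving as both alkoxide donor and final acceptor has not been shown. The oxolane closes by a 5-exo-trig Michael addition. C3 is controlled by the preset C2 centre: the tether reaches the nitroalkene from the face that carries O1, and in the envelope transition state the C2 hydrogen eclipses the nitroalkene while the aryl group points outward, so the aryl and nitromethyl groups should end up trans. C4 is α to the ketone and is set by equilibrium: DBU epimerises it to the isomer with the aroyl group trans to the nitromethyl group, and ring opening by β-elimination is the reverse of a 5-endo-trig closure and therefore slow. The step needs the alkoxide to choose the vinyl ketone over the nitroalkene of a second molecule of 10; the monosubstituted acceptor 13, its excess, high dilution and slow addition of base at −78 °C secure this, and the low temperature keeps the benzylic γ-hydrogen of 10 in place. A full equivalent of base is used because nitronate 15 is too weak a base to deprotonate the next alcohol, so a catalytic cycle would stall.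

Step 9
Reactants: 16 (2R,3S,4R)-4-(4-methoxybenzoyl)-3-(nitromethyl)-2-[4-(triisopropylsilyloxy)phenyl]oxolane
Product: 18 (2R,3R,4R)-4-(4-methoxybenzoyl)-2-[4-(triisopropylsilyloxy)phenyl]oxolane-3-carbaldehyde, via sodium nitronate 17 (not isolated)
Conditions: NaOH (1.1 equiv), MeOH/THF, 0 °C; then KMnO4 (0.7 equiv), MgSO4, H2O, 0 °C, short contact
Reagents that add atoms: potassium permanganate, [K+].[O-][Mn](=O)(=O)=O
Why: Oxidative Nef reaction; one equivalent of NaOH converts only the nitromethyl group, the most acidic site, into sodium nitronate 17, whose C=N bond cold KMnO4 cleaves within minutes while MgSO4 buffers the hydroxide formed. The formyl group lies trans to both neighbours, so enolisation at C3 is self-correcting (the descriptor at C3 changes to R only through priorities).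

Step 10
Reactants: 18 (2R,3R,4R)-4-(4-methoxybenzoyl)-2-[4-(triisopropylsilyloxy)phenyl]oxolane-3-carbaldehyde
Product: 19 [(2R,3S,4R)-4-(4-methoxybenzoyl)-2-[4-(triisopropylsilyloxy)phenyl]oxolan-3-yl]methanol
Conditions: NaBH4 (1 equiv), EtOH/CH2Cl2, −78 °C
Reagents that add atoms: none
Why: Chemoselective carbonyl reduction; at −78 °C the aliphatic aldehyde is reduced far faster than the conjugated, electron-rich 4-methoxyphenyl ketone. The trans arrangement of the hydroxymethyl and aroyl groups prevents hemiketal formation.

Step 11
Reactants: 19 [(2R,3S,4R)-4-(4-methoxybenzoyl)-2-[4-(triisopropylsilyloxy)phenyl]oxolan-3-yl]methanol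
Product: 20 [(2R,3S,4R)-4-[(S)-hydroxy(4-methoxyphenyl)methyl]-2-[4-(triisopropylsilyloxy)phenyl]oxolan-3-yl]methanol
Conditions: Me-CBS [1-methyl-3,3-diphenyltetrahydro-1H,3H-pyrrolo[1,2-c][1,3,2]oxazaborole] (0.5 equiv, antipode giving the (S)-carbinol), BH3·SMe2 (2.5 equiv), THF, −20 °C; MeOH
Reagents that add atoms: none
Why: Corey–Bakshi–Shibata reduction; the chosen oxazaborolidine enantiomer places the 4-methoxyphenyl group in the large-group position and delivers hydride to the face that gives the (S)-carbinol. Attack anti to the bulkier C3 branch leads to the same face, so catalyst and substrate should reinforce each other; the extra borane covers the free hydroxyl group.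

Step 12
Reactants: 20 [(2R,3S,4R)-4-[(S)-hydroxy(4-methoxyphenyl)methyl]-2-[4-(triisopropylsilyloxy)phenyl]oxolan-3-yl]methanol
Product: 21 [(2R,3S,4R)-4-[(S)-acetoxy(4-methoxyphenyl)methyl]-2-[4-(triisopropylsilyloxy)phenyl]oxolan-3-yl]methyl acetate
Conditions: Ac2O (4 equiv), pyridine, DMAP (0.1 equiv), CH2Cl2, 0 °C → rt
Reagents that add atoms: acetic anhydride, CC(=O)OC(C)=O
Why: Acylation with nucleophilic catalysis by DMAP; both hydroxyl groups are acetylated under basic conditions, in which the 4-methoxybenzylic acetate cannot ionise and no stereocentre is touched.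

Step 13
Reactants: 21 [(2R,3S,4R)-4-[(S)-acetoxy(4-methoxyphenyl)methyl]-2-[4-(triisopropylsilyloxy)phenyl]oxolan-3-yl]methyl acetate
Product: 22 [(2R,3S,4R)-4-[(S)-acetoxy(4-methoxyphenyl)methyl]-2-(4-hydroxyphenyl)oxolan-3-yl]methyl acetate
Conditions: Bu4NF/AcOH (1:1, 1.5 equiv), THF, 0 °C
Reagents that add atoms: none
Why: Fluoride-induced cleavage of an aryl silyl ether, which is much faster than attack on an ester; acetic acid buffers the phenoxide so that no acetate should be cleaved or transferred and no quinone methide should form at C2.

## Compound list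

1 | (S)-4-hydroxymandelic acid | OC(=O)[C@@H](O)c1ccc(O)cc1 | starting material
2 | methyl (S)-2-hydroxy-2-(4-hydroxyphenyl)acetate | COC(=O)[C@@H](O)c1ccc(O)cc1 | intermediate
3 | methyl (S)-2-hydroxy-2-[4-(triisopropylsilyloxy)phenyl]acetate | COC(=O)[C@@H](O)c1ccc(O[Si](C(C)C)(C(C)C)C(C)C)cc1 | intermediate (not isolated)
4 | methyl (S)-2-(triethylsilyloxy)-2-[4-(triisopropylsilyloxy)phenyl]acetate | COC(=O)[C@@H](O[Si](CC)(CC)CC)c1ccc(O[Si](C(C)C)(C(C)C)C(C)C)cc1 | intermediate
5 | (S)-2-(triethylsilyloxy)-2-[4-(triisopropylsilyloxy)phenyl]acetaldehyde | O=C[C@@H](O[Si](CC)(CC)CC)c1ccc(O[Si](C(C)C)(C(C)C)C(C)C)cc1 | intermediate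
6 | nitromethane | C[N+](=O)[O-] | starting material
7 | (2RS,3S)-1-nitro-3-(triethylsilyloxy)-3-[4-(triisopropylsilyloxy)phenyl]propan-2-ol | [O-][N+](=O)CC(O)[C@@H](O[Si](CC)(CC)CC)c1ccc(O[Si](C(C)C)(C(C)C)C(C)C)cc1 | intermediate
8 | (2RS,3S)-1-nitro-3-(triethylsilyloxy)-3-[4-(triisopropylsilyloxy)phenyl]propan-2-yl methanesulfonate | CS(=O)(=O)OC(C[N+](=O)[O-])[C@@H](O[Si](CC)(CC)CC)c1ccc(O[Si](C(C)C)(C(C)C)C(C)C)cc1 | intermediate (not isolated)
9 | (R,E)-triethyl({3-nitro-1-[4-(triisopropylsilyloxy)phenyl]prop-2-en-1-yl}oxy)silane | [O-][N+](=O)/C=C/[C@@H](O[Si](CC)(CC)CC)c1ccc(O[Si](C(C)C)(C(C)C)C(C)C)cc1 | intermediate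
10 | (R,E)-3-nitro-1-[4-(triisopropylsilyloxy)phenyl]prop-2-en-1-ol | O=[N+]([O-])/C=C/[C@@H](O)c1ccc(O[Si](C(C)C)(C(C)C)C(C)C)cc1 | intermediate
11 | 1-(4-methoxyphenyl)ethanone | COc1ccc(C(C)=O)cc1 | starting material
12 | 3-(diisopropylamino)-1-(4-methoxyphenyl)propan-1-one | COc1ccc(C(=O)CCN(C(C)C)C(C)C)cc1 | intermediate (not isolated)
13 | 1-(4-methoxyphenyl)prop-2-en-1-one | COc1ccc(C(=O)C=C)cc1 | intermediate
14 | potassium (Z)-enolate of (R,E)-1-(4-methoxyphenyl)-3-({3-nitro-1-[4-(triisopropylsilyloxy)phenyl]prop-2-en-1-yl}oxy)propan-1-one | COc1ccc(/C([O-])=C/CO[C@H](/C=C/[N+](=O)[O-])c2ccc(O[Si](C(C)C)(C(C)C)C(C)C)cc2)cc1.[K+] | intermediate (not isolated)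
15 | potassium nitronate of 16 | COc1ccc(C(=O)[C@H]2CO[C@@H](c3ccc(O[Si](C(C)C)(C(C)C)C(C)C)cc3)[C@@H]2C=[N+]([O-])[O-])cc1.[K+] | intermediate (not isolated)
16 | (2R,3S,4R)-4-(4-methoxybenzoyl)-3-(nitromethyl)-2-[4-(triisopropylsilyloxy)phenyl]oxolane | COc1ccc(C(=O)[C@H]2CO[C@@H](c3ccc(O[Si](C(C)C)(C(C)C)C(C)C)cc3)[C@@H]2C[N+](=O)[O-])cc1 | intermediate
17 | sodium nitronate of 16 | COc1ccc(C(=O)[C@H]2CO[C@@H](c3ccc(O[Si](C(C)C)(C(C)C)C(C)C)cc3)[C@@H]2C=[N+]([O-])[O-])cc1.[Na+] | intermediate (not isolated)
18 | (2R,3R,4R)-4-(4-methoxybenzoyl)-2-[4-(triisopropylsilyloxy)phenyl]oxolane-3-carbaldehyde | COc1ccc(C(=O)[C@H]2CO[C@@H](c3ccc(O[Si](C(C)C)(C(C)C)C(C)C)cc3)[C@@H]2C=O)cc1 | intermediate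
19 | [(2R,3S,4R)-4-(4-methoxybenzoyl)-2-[4-(triisopropylsilyloxy)phenyl]oxolan-3-yl]methanol | COc1ccc(C(=O)[C@H]2CO[C@@H](c3ccc(O[Si](C(C)C)(C(C)C)C(C)C)cc3)[C@@H]2CO)cc1 | intermediate
20 | [(2R,3S,4R)-4-[(S)-hydroxy(4-methoxyphenyl)methyl]-2-[4-(triisopropylsilyloxy)phenyl]oxolan-3-yl]methanol | COc1ccc([C@@H](O)[C@H]2CO[C@@H](c3ccc(O[Si](C(C)C)(C(C)C)C(C)C)cc3)[C@@H]2CO)cc1 | intermediate
21 | [(2R,3S,4R)-4-[(S)-acetoxy(4-methoxyphenyl)methyl]-2-[4-(triisopropylsilyloxy)phenyl]oxolan-3-yl]methyl acetate | COc1ccc([C@@H](OC(C)=O)[C@H]2CO[C@@H](c3ccc(O[Si](C(C)C)(C(C)C)C(C)C)cc3)[C@@H]2COC(C)=O)cc1 | intermediate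
22 | [(2R,3S,4R)-4-[(S)-acetoxy(4-methoxyphenyl)methyl]-2-(4-hydroxyphenyl)oxolan-3-yl]methyl acetate | COc1ccc([C@@H](OC(C)=O)[C@H]2CO[C@@H](c3ccc(O)cc3)[C@@H]2COC(C)=O)cc1 | target

## Step count and least certain steps

Total: 13 steps. Longest linear sequence: 12 steps (steps 1–6 and 8–13).

**Step 8 (key step, proposed new method).**
- What may go wrong: the alkoxide of 10 may add to the nitroalkene of a second molecule (oligomerisation), since that acceptor is intrinsically the more electrophilic one. Base may also shift the benzylic γ-hydrogen of 10, which gives a saturated nitro ketone and destroys the C2 centre. Nitronate 15 may add to surplus 13.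
- Fallback: set out from 10 and 13 and return at 16 in two known operations, so that no alkoxide ever meets the nitroalkene. Brønsted-acid-catalysed oxa-Michael addition of the alcohol to the vinyl ketone (Tf2NH, 5 mol%, CH2Cl2, 0 °C) should give (R,E)-1-(4-methoxyphenyl)-3-({3-nitro-1-[4-(triisopropylsilyloxy)phenyl]prop-2-en-1-yl}oxy)propan-1-one F1. Kinetic enolisation of the ketone with LiN(SiMe3)2 in THF at −78 °C should then close the ring by the intramolecular Michael addition of a ketone enolate to a nitroalkene. Quenching with acetic acid and the same DBU equilibration at C4 lead to 16.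

**Step 4.**
- What may go wrong: loss of enantiomeric purity by enolisation of aldehyde 5 before or during the nitroaldol addition, because its α-hydrogen is both benzylic and next to the formyl group.
- Fallback: set out from ester 4 and return at 7 without ever making the aldehyde. Hydrolysis with Me3SnOH in 1,2-dichloroethane at 80 °C gives (S)-2-(triethylsilyloxy)-2-[4-(triisopropylsilyloxy)phenyl]acetic acid F2. 1,1'-Carbonyldiimidazole converts it into (S)-1-(imidazol-1-yl)-2-(triethylsilyloxy)-2-[4-(triisopropylsilyloxy)phenyl]ethan-1-one F3. This acylates 6, deprotonated with KOt-Bu in THF/DMSO, to give (S)-1-nitro-3-(triethylsilyloxy)-3-[4-(triisopropylsilyloxy)phenyl]propan-2-one F4. F4 exists as its nitronate under the reaction conditions, which protects the benzylic hydrogen. Reduction with NaBH4 in MeOH at −20 °C gives 7.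

**Step 9.**
- What may go wrong: over-oxidation of the new aldehyde to the acid, or enolisation at C3 in the basic aqueous medium followed by oxidative degradation. Partial loss of the aryl silyl ether in methanolic hydroxide is a lesser concern.
- Fallback: set out from 16 and return at 19, accepting the higher oxidation level on purpose. NaNO2 and AcOH in DMSO at 35 °C convert the primary nitro group into (2R,3R,4R)-4-(4-methoxybenzoyl)-2-[4-(triisopropylsilyloxy)phenyl]oxolane-3-carboxylic acid F5. BH3·SMe2 in THF at 0 °C reduces the carboxylic acid faster than the deactivated aryl ketone and gives 19, so aldehyde 18 is bypassed.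

**Step 11.**
- What may go wrong: poor facial selectivity. The 4-methoxyphenyl group and the branched oxolanyl group differ less in effective size than the aryl/methyl pair for which the catalyst is reliable, and the alkoxyborane formed at the free hydroxymethyl group may deliver hydride without the catalyst.
- Fallback: set out from 19 and return at 21, removing the free hydroxyl group and changing the mode of recognition. Acetylation (Ac2O, pyridine) gives [(2R,3S,4R)-4-(4-methoxybenzoyl)-2-[4-(triisopropylsilyloxy)phenyl]oxolan-3-yl]methyl acetate F6. Noyori–Ikariya transfer hydrogenation with RuCl[(S,S)-TsDPEN](p-cymene) and HCO2H/Et3N, which recognises the arene through a CH–π contact and not by size, should give [(2R,3S,4R)-4-[(S)-hydroxy(4-methoxyphenyl)methyl]-2-[4-(triisopropylsilyloxy)phenyl]oxolan-3-yl]methyl acetate F7. A second acetylation (Ac2O, pyridine, DMAP) gives 21.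

**Step 13.**
- What may go wrong: cleavage or transfer of an acetate under the basic fluoride source, or opening of the C2–O1 bond through a quinone methide once the phenoxide is free.
- Fallback: set out from 20 and return at 22, with the silyl group removed before any acetate is present. Bu4NF/AcOH in THF gives [(2R,3S,4R)-4-[(S)-hydroxy(4-methoxyphenyl)methyl]-2-(4-hydroxyphenyl)oxolan-3-yl]methanol F8. Exhaustive acetylation (Ac2O, pyridine, DMAP) gives [(2R,3S,4R)-4-[(S)-acetoxy(4-methoxyphenyl)methyl]-2-(4-acetoxyphenyl)oxolan-3-yl]methyl acetate F9, which has the same structure as A8. The aryl acetate, the only activated ester, is then removed selectively with NH4OAc in aqueous MeOH at rt to give 22.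

## Further compounds

F1 | step 8 | (R,E)-1-(4-methoxyphenyl)-3-({3-nitro-1-[4-(triisopropylsilyloxy)phenyl]prop-2-en-1-yl}oxy)propan-1-one | COc1ccc(C(=O)CCO[C@H](/C=C/[N+](=O)[O-])c2ccc(O[Si](C(C)C)(C(C)C)C(C)C)cc2)cc1
F2 | step 4 | (S)-2-(triethylsilyloxy)-2-[4-(triisopropylsilyloxy)phenyl]acetic acid | OC(=O)[C@@H](O[Si](CC)(CC)CC)c1ccc(O[Si](C(C)C)(C(C)C)C(C)C)cc1
F3 | step 4 | (S)-1-(imidazol-1-yl)-2-(triethylsilyloxy)-2-[4-(triisopropylsilyloxy)phenyl]ethan-1-one | O=C(n1ccnc1)[C@@H](O[Si](CC)(CC)CC)c1ccc(O[Si](C(C)C)(C(C)C)C(C)C)cc1
F4 | step 4 | (S)-1-nitro-3-(triethylsilyloxy)-3-[4-(triisopropylsilyloxy)phenyl]propan-2-one | [O-][N+](=O)CC(=O)[C@@H](O[Si](CC)(CC)CC)c1ccc(O[Si](C(C)C)(C(C)C)C(C)C)cc1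
F5 | step 9 | (2R,3R,4R)-4-(4-methoxybenzoyl)-2-[4-(triisopropylsilyloxy)phenyl]oxolane-3-carboxylic acid | COc1ccc(C(=O)[C@H]2CO[C@@H](c3ccc(O[Si](C(C)C)(C(C)C)C(C)C)cc3)[C@@H]2C(=O)O)cc1
F6 | step 11 | [(2R,3S,4R)-4-(4-methoxybenzoyl)-2-[4-(triisopropylsilyloxy)phenyl]oxolan-3-yl]methyl acetate | COc1ccc(C(=O)[C@H]2CO[C@@H](c3ccc(O[Si](C(C)C)(C(C)C)C(C)C)cc3)[C@@H]2COC(C)=O)cc1
F7 | step 11 | [(2R,3S,4R)-4-[(S)-hydroxy(4-methoxyphenyl)methyl]-2-[4-(triisopropylsilyloxy)phenyl]oxolan-3-yl]methyl acetate | COc1ccc([C@@H](O)[C@H]2CO[C@@H](c3ccc(O[Si](C(C)C)(C(C)C)C(C)C)cc3)[C@@H]2COC(C)=O)cc1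
F8 | step 13 | [(2R,3S,4R)-4-[(S)-hydroxy(4-methoxyphenyl)methyl]-2-(4-hydroxyphenyl)oxolan-3-yl]methanol | COc1ccc([C@@H](O)[C@H]2CO[C@@H](c3ccc(O)cc3)[C@@H]2CO)cc1
F9 | step 13 | [(2R,3S,4R)-4-[(S)-acetoxy(4-methoxyphenyl)methyl]-2-(4-acetoxyphenyl)oxolan-3-yl]methyl acetate | COc1ccc([C@@H](OC(C)=O)[C@H]2CO[C@@H](c3ccc(OC(C)=O)cc3)[C@@H]2COC(C)=O)cc1
A1 | alternative 1 | trans,trans-3-(hydroxymethyl)-4-[2-(4-methoxyphenyl)-1,3-dithian-2-yl]-5-[(1R,2S,5R)-menthyloxy]oxolan-2-one | COc1ccc(C3(SCCCS3)[C@H]2[C@H](O[C@@H]4C[C@H](C)CC[C@H]4C(C)C)OC(=O)[C@@H]2CO)cc1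
A2 | alternative 1 | (5R)-5-[(1R,2S,5R)-menthyloxy]furan-2(5H)-one | O=C1C=C[C@H](O[C@@H]2C[C@H](C)CC[C@H]2C(C)C)O1
A3 | alternative 1 | 2-(4-methoxyphenyl)-1,3-dithiane | COc1ccc(C2SCCCS2)cc1
A4 | alternative 1 | formaldehyde | C=O
A5 | alternative 2 | [(2R,3S,4R)-4-[(S)-(tert-butyldimethylsilyloxy)(4-methoxyphenyl)methyl]-2-(4-hydroxyphenyl)oxolan-3-yl]methanol | COc1ccc([C@@H](O[Si](C)(C)C(C)(C)C)[C@H]2CO[C@@H](c3ccc(O)cc3)[C@@H]2CO)cc1
A6 | alternative 2 | (2R,3S)-2-[(S)-(tert-butyldimethylsilyloxy)(4-methoxyphenyl)methyl]-3-(4-hydroxybenzyl)butane-1,4-diol | COc1ccc([C@@H](O[Si](C)(C)C(C)(C)C)[C@@H](CO)[C@@H](CO)Cc2ccc(O)cc2)cc1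
A7 | alternative 2 | para-quinone methide of A6 (4-alkylidenecyclohexa-2,5-dien-1-one) | COc1ccc([C@@H](O[Si](C)(C)C(C)(C)C)[C@@H](CO)[C@@H](CO)C=C2C=CC(=O)C=C2)cc1
A8 | alternative 3 | [(2R,3S,4R)-4-[(S)-acetoxy(4-methoxyphenyl)methyl]-2-(4-acetoxyphenyl)oxolan-3-yl]methyl acetate | COc1ccc([C@@H](OC(C)=O)[C@H]2CO[C@@H](c3ccc(OC(C)=O)cc3)[C@@H]2COC(C)=O)cc1
A9 | alternative 3 | (2S,E)-2-[(R)-(4-acetoxyphenyl)(hydroxy)methyl]-4-(4-methoxyphenyl)but-3-en-1-yl acetate | COc1ccc(/C=C/[C@@H](COC(C)=O)[C@@H](O)c2ccc(OC(C)=O)cc2)cc1
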